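**Plan**
- Retrosynthesis: the C4 and C4'' ketones go back to carbinols and C3–H/C4–OH to a C3=C4 alkene; ring C is then cut across C3=C4 (metathesis), followed by O1–C8a (fluoride displacement), C3–C8'' (enolate arylation) and, in unit 2, C2''–aryl (conjugate addition to a chromone).
- Enabling feature: C3 is configurationally labile only because C4 is a carbonyl, so C3 and C4 are carried as the two alkene termini of ring C beside the allylic ether carbon C2, the only stereocentre of unit 1 (rings A, C, B) at ring closure.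
- Forward order: unit 2 (rings D, F, E) first, as a silyl-protected 8''-bromoflavan-4''-ol; C3 and C2 are grafted onto C8'' together with ring B; ring A is hung on O1; ring C closes last.
- Stereochemistry: C2'' from ligand-controlled conjugate arylation; C2 from an oxazaborolidine reduction (kept through the SNAr steps, where no bond to C2 is broken); C3 from hydroboration anti to the pseudoaxial ring B, which gives the 2,3-cis arrangement encoded in the target SMILES.

Key step: step 16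

Remark 1 (assumption): in step 10 the ring B aryl, coplanar with the carbonyl, is taken as the large group and the twisted 1-arylvinyl group as the small one; should the sense prove opposite, the (R)-oxazaborolidine is used.
Remark 2 (assumption): (S)-t-BuPyOX is taken to give (2R)-flavanones, by analogy with its additions to cyclic enones; otherwise the (R)-ligand is used.
Abbreviation: Fv = (2R,4R)-5,7-bis(benzyloxy)-2-[4-(benzyloxy)phenyl]-4-[(tert-butyldimethylsilyl)oxy]chroman-8-yl (ring D, bonded through C8'').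

Step 1
Reactants: 1 2,4,6-trihydroxyacetophenone
Product: 2 1-[2-hydroxy-4,6-bis(benzyloxy)phenyl]ethanone
Conditions: BnBr (2.1 equiv), K2CO3, DMF, 20 °C
Reagents that add atoms: benzyl bromide, BrCc1ccccc1
Why: Williamson etherification; the hydroxyl hydrogen-bonded to the acetyl group is the least nucleophilic, so alkylation should stop at the 4,6-dibenzyl ether.

Step 2
Reactants: 2 1-[2-hydroxy-4,6-bis(benzyloxy)phenyl]ethanone
Product: 4 5,7-bis(benzyloxy)-4H-chromen-4-one, via enaminone 3 (not isolated)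
Conditions: Me2NCH(OMe)2, toluene, 95 °C; then 2 M HCl, CH2Cl2, 40 °C
Reagents that add atoms: N,N-dimethylformamide dimethyl acetal, COC(OC)N(C)C
Why: Enaminone condensation of the methyl ketone followed by acid-promoted addition–elimination of the phenol (loss of dimethylamine) is the standard chromone synthesis and supplies C2'' as the enone β-carbon.

Step 3
Reactants: 4 5,7-bis(benzyloxy)-4H-chromen-4-one; 5 4-(benzyloxy)phenylboronic acid
Product: 6 (2R)-5,7-bis(benzyloxy)-2-[4-(benzyloxy)phenyl]chroman-4-one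
Conditions: Pd(OCOCF3)2 (5 mol %), (S)-t-BuPyOX (6 mol %), NH4PF6 (30 mol %), H2O, ClCH2CH2Cl, 60 °C
Reagents that add atoms: none
Why: Palladium-catalysed asymmetric conjugate addition of an arylboronic acid to a chromone (transmetalation, face-selective insertion of C2''=C3'' into the aryl–palladium bond, protonolysis of the enolate) should set C2'' as R under control of the pyridine–oxazoline ligand, and the neutral medium should not open the flavanone.

Step 4
Reactants: 6 (2R)-5,7-bis(benzyloxy)-2-[4-(benzyloxy)phenyl]chroman-4-one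
Product: 7 (2R,4R)-5,7-bis(benzyloxy)-2-[4-(benzyloxy)phenyl]chroman-4-ol
Conditions: NaBH4, THF/MeOH, 0 °C
Reagents that add atoms: none
Why: Hydride reduction lowers C4'' to the carbinol because a flavanone carbonyl would enolise, ring-open or be reduced in steps 8 to 17; axial hydride delivery to the half-chair with equatorial 2-aryl should give the 2,4-cis (4R) alcohol, a centre erased again in step 19.

Step 5
Reactants: 7 (2R,4R)-5,7-bis(benzyloxy)-2-[4-(benzyloxy)phenyl]chroman-4-ol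
Product: 8 tert-butyl{[(2R,4R)-5,7-bis(benzyloxy)-2-[4-(benzyloxy)phenyl]chroman-4-yl]oxy}dimethylsilane (Fv–H)
Conditions: TBSCl, imidazole, DMF, 25 °C
Reagents that add atoms: tert-butyldimethylsilyl chloride, CC(C)(C)[Si](C)(C)Cl
Why: Imidazole-promoted silylation gives a base-, hydride- and borane-stable ether that fluoride removes without acid, which matters because this benzylic C–O bond ionises easily.

Step 6
Reactants: 8 Fv–H
Product: 9 {[(2R,4R)-5,7-bis(benzyloxy)-2-[4-(benzyloxy)phenyl]-8-bromochroman-4-yl]oxy}(tert-butyl)dimethylsilane (Fv–Br)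
Conditions: NBS (1.0 equiv), CH2Cl2, −78 → 0 °C
Reagents that add atoms: N-bromosuccinimide, BrN1C(=O)CCC1=O
Why: Electrophilic aromatic bromination; in 5,7-dibenzyloxyflavans C8 (between O1 and the 7-benzyloxy group) is the known site of attack, C6 being flanked by two benzyloxy groups of which the 5-substituent is pushed towards it by the peri silyloxy group.

Step 7
Reactants: 10 3',4'-dihydroxyacetophenone
Product: 11 1-[3,4-bis(benzyloxy)phenyl]ethanone
Conditions: BnBr (2.2 equiv), K2CO3, DMF, 60 °C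
Reagents that add atoms: benzyl bromide, BrCc1ccccc1
Why: Williamson etherification of both catechol hydroxyls gives the ring B methyl ketone.

Step 8
Reactants: 9 Fv–Br; 11 1-[3,4-bis(benzyloxy)phenyl]ethanone
Product: 12 1-[3,4-bis(benzyloxy)phenyl]-2-Fv-ethan-1-one
Conditions: Pd2(dba)3 (2.5 mol %), XPhos (6 mol %), NaOt-Bu, toluene, 80 °C
Reagents that add atoms: none
Why: Palladium-catalysed α-arylation of a ketone enolate (oxidative addition of 9 to zerovalent palladium carrying a bulky electron-rich phosphine, enolate binding, reductive elimination) forms C3–C8''; the di-ortho-substituted aryl group allows only monoarylation and fragment 2 now holds no base-sensitive carbonyl.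

Step 9
Reactants: 12 1-[3,4-bis(benzyloxy)phenyl]-2-Fv-ethan-1-one
Product: 14 1-[3,4-bis(benzyloxy)phenyl]-2-Fv-prop-2-en-1-one, via Mannich base 13 (not isolated)
Conditions: CH2(NMe2)2, Ac2O, THF, 60 °C
Reagents that add atoms: bis(dimethylamino)methane, CN(C)CN(C)C
Why: Mannich reaction of the only enolisable CH2 with the iminium acetate formed in situ, then β-elimination of dimethylamine, is the usual α-methylenation of deoxybenzoins and turns C3 into a 1,1-disubstituted alkene carbon.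

Step 10
Reactants: 14 1-[3,4-bis(benzyloxy)phenyl]-2-Fv-prop-2-en-1-one
Product: 15 (1S)-1-[3,4-bis(benzyloxy)phenyl]-2-Fv-prop-2-en-1-ol
Conditions: (S)-Me-CBS oxazaborolidine (0.3 equiv), catecholborane, toluene, −78 → −40 °C; then MeOH, aq. NaOH wash
Reagents that add atoms: none
Why: Corey–Bakshi–Shibata reduction (1,2-selective with catecholborane, which leaves the alkene alone); hydride is delivered within the catalyst–borane–ketone complex to the face fixed by the planar ring B aryl as the large group (remark 1), setting the future C2 as S here, which becomes R once C3 is sp3.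

Step 11
Reactants: 16 2,6-difluoro-4-hydroxybenzonitrile
Product: 17 4-(benzyloxy)-2,6-difluorobenzonitrile
Conditions: BnBr, K2CO3, DMF, 25 °C
Reagents that add atoms: benzyl bromide, BrCc1ccccc1
Why: Williamson etherification of the acidic phenol gives a ring A precursor with two equivalent fluorines ortho to the activating nitrile.

Step 12
Reactants: 15 (1S)-1-[3,4-bis(benzyloxy)phenyl]-2-Fv-prop-2-en-1-ol; 17 4-(benzyloxy)-2,6-difluorobenzonitrile
Product: 18 4-(benzyloxy)-2-{[(1S)-1-[3,4-bis(benzyloxy)phenyl]-2-Fv-prop-2-en-1-yl]oxy}-6-fluorobenzonitrile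
Conditions: KN(SiMe3)2 (1.05 equiv), THF, −78 °C; then 17 (1.3 equiv), −78 → 20 °C
Reagents that add atoms: none
Why: Nucleophilic aromatic substitution by addition–elimination; the hindered alkoxide meets the arene while it carries two fluorines and one donor only, a nitrile (unlike an aldehyde) cannot accept hydride or form a hemiacetal, and the carbinol C–O bond is not broken, so O1–C8a forms with retention at C2.

Step 13
Reactants: 18 4-(benzyloxy)-2-{[(1S)-1-[3,4-bis(benzyloxy)phenyl]-2-Fv-prop-2-en-1-yl]oxy}-6-fluorobenzonitrile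
Product: 19 2,4-bis(benzyloxy)-6-{[(1S)-1-[3,4-bis(benzyloxy)phenyl]-2-Fv-prop-2-en-1-yl]oxy}benzonitrile
Conditions: BnOH (3 equiv), KN(SiMe3)2 (2.5 equiv), THF, 0 → 50 °C
Reagents that add atoms: benzyl alcohol, OCc1ccccc1
Why: Second nucleophilic aromatic substitution; the remaining, now deactivated fluorine is displaced by a small alkoxide used in excess, and THF (not a dipolar aprotic solvent) keeps the alkoxide too weak a base to touch the allylic, benzylic C2–H.

Step 14
Reactants: 19 2,4-bis(benzyloxy)-6-{[(1S)-1-[3,4-bis(benzyloxy)phenyl]-2-Fv-prop-2-en-1-yl]oxy}benzonitrile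
Product: 21 2,4-bis(benzyloxy)-6-{[(1S)-1-[3,4-bis(benzyloxy)phenyl]-2-Fv-prop-2-en-1-yl]oxy}benzaldehyde, via aluminated aldimine 20 (not isolated)
Conditions: i-Bu2AlH, CH2Cl2, −78 → 0 °C; then aq. KNaC4H4O6, wet SiO2
Reagents that add atoms: water, O
Why: Partial reduction of a nitrile with i-Bu2AlH stops at the N-aluminio aldimine, which near-neutral hydrolysis converts into the aldehyde (future C4) without ionising the C2–O or C4''–O bonds.

Step 15
Reactants: 21 2,4-bis(benzyloxy)-6-{[(1S)-1-[3,4-bis(benzyloxy)phenyl]-2-Fv-prop-2-en-1-yl]oxy}benzaldehyde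
Product: 22 1,5-bis(benzyloxy)-3-{[(1S)-1-[3,4-bis(benzyloxy)phenyl]-2-Fv-prop-2-en-1-yl]oxy}-2-ethenylbenzene
Conditions: Ph3PCH3Br, KOt-Bu, THF, 0 → 20 °C
Reagents that add atoms: methyltriphenylphosphonium bromide, C[P+](c1ccccc1)(c1ccccc1)c1ccccc1.[Br-]
Why: Wittig methylenation with the smallest ylide converts the non-enolisable, di-ortho-substituted aldehyde into the ring A styrene, completing the 1,7-diene.

Step 16
Reactants: 22 1,5-bis(benzyloxy)-3-{[(1S)-1-[3,4-bis(benzyloxy)phenyl]-2-Fv-prop-2-en-1-yl]oxy}-2-ethenylbenzene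
Product: 23 (2S)-5,7-bis(benzyloxy)-2-[3,4-bis(benzyloxy)phenyl]-3-Fv-2H-chromene
Conditions: RuCl2(H2IMes)(PCy3)(=CHPh) (second-generation Grubbs catalyst, 10 mol %), 1,4-benzoquinone (20 mol %), toluene (5 mM), 80 °C, argon, dark
Reagents that add atoms: none
Why: Ring-closing olefin metathesis: the ruthenium carbene exchanges onto the ring A styrene to give the C4 alkylidene, which adds across the 1,1-disubstituted C3=CH2 alkene to a ruthenacyclobutane whose cycloreversion forms C3=C4 and releases Ru=CH2, ethene being lost. The closest known reaction type is the ring-closing metathesis of 2-vinylphenyl 2-arylallyl ethers to 3-aryl-2H-chromenes; the di-ortho-substituted ring D on C3 and the aryl group on C2 make this a more crowded member of that class. Ring C closes as a six-membered 2H-pyran from the 1,7-diene, both reacting carbons ending endocyclic. No stereocentre is formed, and C2, which has no acidic or ionisable neighbour under these neutral conditions, is carried through unchanged (the descriptor stays S only because C3 is still sp2). The step needs ring closure to win over dimerisation and over allyl-ether isomerisation: the aryl ether holds the two alkenes in a 1,7-relationship, the hindered 1,1-disubstituted alkene cannot homodimerise, high dilution and benzoquinone as hydride scavenger cover the rest, and light is excluded because 2H-chromenes open photochemically.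

Step 17
Reactants: 23 (2S)-5,7-bis(benzyloxy)-2-[3,4-bis(benzyloxy)phenyl]-3-Fv-2H-chromene
Product: 25 (2R,3S,4S)-5,7-bis(benzyloxy)-2-[3,4-bis(benzyloxy)phenyl]-3-Fv-chroman-4-ol, via alkylborane 24 (not isolated)
Conditions: BH3·SMe2, THF, 0 → 25 °C; then NaBO3·4H2O, H2O, 25 °C
Reagents that add atoms: borane–dimethyl sulfide, B.CSC (boron stays only in 24); sodium perborate, [Na+].[O-]OB=O (oxygen at C4)
Why: Hydroboration–oxidation, as known for 3-aryl-2H-chromenes giving trans-isoflavan-4-ols: boron should go to the less substituted C4 and hydrogen to C3 in a syn addition on the face opposite ring B, which allylic 1,2-strain with ring D holds pseudoaxial at C2, so that C3–H lands trans to ring B and rings B and D become cis, with oxidation retaining configuration at C4.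

Step 18
Reactants: 25 (2R,3S,4S)-5,7-bis(benzyloxy)-2-[3,4-bis(benzyloxy)phenyl]-3-Fv-chroman-4-ol
Product: 26 (2R,3S,4S)-5,7-bis(benzyloxy)-2-[3,4-bis(benzyloxy)phenyl]-3-[(2R,4R)-5,7-bis(benzyloxy)-2-[4-(benzyloxy)phenyl]-4-hydroxychroman-8-yl]chroman-4-ol
Conditions: Bu4NF, THF, 0 → 20 °C
Reagents that add atoms: none
Why: Fluoride-induced desilylation frees the C4'' carbinol under non-acidic conditions, so neither electron-rich benzylic alcohol ionises.

Step 19
Reactants: 26 the C4,C4''-diol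
Product: 27 (2R,3R)-5,7-bis(benzyloxy)-2-[3,4-bis(benzyloxy)phenyl]-3-[(2R)-5,7-bis(benzyloxy)-2-[4-(benzyloxy)phenyl]-4-oxochroman-8-yl]chroman-4-one
Conditions: Dess–Martin periodinane (3 equiv), NaHCO3, CH2Cl2, 0 → 20 °C
Reagents that add atoms: none
Why: Dess–Martin oxidation converts both benzylic carbinols into the aryl ketones in a buffered, non-enolising medium, so the kinetically installed cis configuration at C3 (now α to C4=O) should survive if work-up and purification stay neutral.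

Step 20
Reactants: 27 the heptabenzyl diketone
Product: 28 (2R,3R)-2-(3,4-dihydroxyphenyl)-5,7-dihydroxy-3-[(2R)-5,7-dihydroxy-2-(4-hydroxyphenyl)-4-oxochroman-8-yl]chroman-4-one (CNP0105436.4)
Conditions: H2 (1 atm), Pd/C, EtOAc/MeOH, 20 °C
Reagents that add atoms: none
Why: Catalytic hydrogenolysis cleaves the seven benzyl ethers under neutral conditions that leave the aryl ketones and the C3 configuration alone, as in routine debenzylations of benzylated flavanones.

**Compound list**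
1 | 2,4,6-trihydroxyacetophenone | CC(=O)c1c(O)cc(O)cc1O | starting material
2 | 1-[2-hydroxy-4,6-bis(benzyloxy)phenyl]ethanone | CC(=O)c1c(O)cc(OCc2ccccc2)cc1OCc1ccccc1 | intermediate
3 | (E)-1-[2-hydroxy-4,6-bis(benzyloxy)phenyl]-3-(dimethylamino)prop-2-en-1-one (enaminone) | CN(C)/C=C/C(=O)c1c(O)cc(OCc2ccccc2)cc1OCc1ccccc1 | intermediate (not isolated)
4 | 5,7-bis(benzyloxy)-4H-chromen-4-one | O=c1ccoc2cc(OCc3ccccc3)cc(OCc3ccccc3)c12 | intermediate
5 | 4-(benzyloxy)phenylboronic acid | OB(O)c1ccc(OCc2ccccc2)cc1 | starting material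
6 | (2R)-5,7-bis(benzyloxy)-2-[4-(benzyloxy)phenyl]chroman-4-one | O=C1C[C@H](c2ccc(OCc3ccccc3)cc2)Oc2cc(OCc3ccccc3)cc(OCc3ccccc3)c21 | intermediate
7 | (2R,4R)-5,7-bis(benzyloxy)-2-[4-(benzyloxy)phenyl]chroman-4-ol | O[C@@H]1C[C@H](c2ccc(OCc3ccccc3)cc2)Oc2cc(OCc3ccccc3)cc(OCc3ccccc3)c21 | intermediate
8 | Fv–H, the tert-butyldimethylsilyl ether of 7 | CC(C)(C)[Si](C)(C)O[C@@H]1C[C@H](c2ccc(OCc3ccccc3)cc2)Oc2cc(OCc3ccccc3)cc(OCc3ccccc3)c21 | intermediate
9 | Fv–Br, the 8-bromo derivative of 8 | CC(C)(C)[Si](C)(C)O[C@@H]1C[C@H](c2ccc(OCc3ccccc3)cc2)Oc2c(Br)c(OCc3ccccc3)cc(OCc3ccccc3)c21 | intermediate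
10 | 3',4'-dihydroxyacetophenone | CC(=O)c1ccc(O)c(O)c1 | starting material
11 | 1-[3,4-bis(benzyloxy)phenyl]ethanone | CC(=O)c1ccc(OCc2ccccc2)c(OCc2ccccc2)c1 | intermediate
12 | 1-[3,4-bis(benzyloxy)phenyl]-2-Fv-ethan-1-one | CC(C)(C)[Si](C)(C)O[C@@H]1C[C@H](c2ccc(OCc3ccccc3)cc2)Oc2c(CC(=O)c3ccc(OCc4ccccc4)c(OCc4ccccc4)c3)c(OCc3ccccc3)cc(OCc3ccccc3)c21 | intermediate
13 | 1-[3,4-bis(benzyloxy)phenyl]-3-(dimethylamino)-2-Fv-propan-1-one (Mannich base, both C2 epimers) | CC(C)(C)[Si](C)(C)O[C@@H]1C[C@H](c2ccc(OCc3ccccc3)cc2)Oc2c(C(CN(C)C)C(=O)c3ccc(OCc4ccccc4)c(OCc4ccccc4)c3)c(OCc3ccccc3)cc(OCc3ccccc3)c21 | intermediate (not isolated)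
14 | 1-[3,4-bis(benzyloxy)phenyl]-2-Fv-prop-2-en-1-one | CC(C)(C)[Si](C)(C)O[C@@H]1C[C@H](c2ccc(OCc3ccccc3)cc2)Oc2c(C(=C)C(=O)c3ccc(OCc4ccccc4)c(OCc4ccccc4)c3)c(OCc3ccccc3)cc(OCc3ccccc3)c21 | intermediate
15 | (1S)-1-[3,4-bis(benzyloxy)phenyl]-2-Fv-prop-2-en-1-ol | CC(C)(C)[Si](C)(C)O[C@@H]1C[C@H](c2ccc(OCc3ccccc3)cc2)Oc2c(C(=C)[C@@H](O)c3ccc(OCc4ccccc4)c(OCc4ccccc4)c3)c(OCc3ccccc3)cc(OCc3ccccc3)c21 | intermediate
16 | 2,6-difluoro-4-hydroxybenzonitrile | N#Cc1c(F)cc(O)cc1F | starting material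
17 | 4-(benzyloxy)-2,6-difluorobenzonitrile | N#Cc1c(F)cc(OCc2ccccc2)cc1F | intermediate
18 | 4-(benzyloxy)-2-{[(1S)-1-[3,4-bis(benzyloxy)phenyl]-2-Fv-prop-2-en-1-yl]oxy}-6-fluorobenzonitrile | CC(C)(C)[Si](C)(C)O[C@@H]1C[C@H](c2ccc(OCc3ccccc3)cc2)Oc2c(C(=C)[C@@H](Oc3cc(OCc4ccccc4)cc(F)c3C#N)c3ccc(OCc4ccccc4)c(OCc4ccccc4)c3)c(OCc3ccccc3)cc(OCc3ccccc3)c21 | intermediate
19 | 2,4-bis(benzyloxy)-6-{[(1S)-1-[3,4-bis(benzyloxy)phenyl]-2-Fv-prop-2-en-1-yl]oxy}benzonitrile | CC(C)(C)[Si](C)(C)O[C@@H]1C[C@H](c2ccc(OCc3ccccc3)cc2)Oc2c(C(=C)[C@@H](Oc3cc(OCc4ccccc4)cc(OCc4ccccc4)c3C#N)c3ccc(OCc4ccccc4)c(OCc4ccccc4)c3)c(OCc3ccccc3)cc(OCc3ccccc3)c21 | intermediate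
20 | N-(diisobutylalumanyl) aldimine of 21 | CC(C)(C)[Si](C)(C)O[C@@H]1C[C@H](c2ccc(OCc3ccccc3)cc2)Oc2c(C(=C)[C@@H](Oc3cc(OCc4ccccc4)cc(OCc4ccccc4)c3C=N[Al](CC(C)C)CC(C)C)c3ccc(OCc4ccccc4)c(OCc4ccccc4)c3)c(OCc3ccccc3)cc(OCc3ccccc3)c21 | intermediate (not isolated)
21 | 2,4-bis(benzyloxy)-6-{[(1S)-1-[3,4-bis(benzyloxy)phenyl]-2-Fv-prop-2-en-1-yl]oxy}benzaldehyde | CC(C)(C)[Si](C)(C)O[C@@H]1C[C@H](c2ccc(OCc3ccccc3)cc2)Oc2c(C(=C)[C@@H](Oc3cc(OCc4ccccc4)cc(OCc4ccccc4)c3C=O)c3ccc(OCc4ccccc4)c(OCc4ccccc4)c3)c(OCc3ccccc3)cc(OCc3ccccc3)c21 | intermediate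
22 | 1,5-bis(benzyloxy)-3-{[(1S)-1-[3,4-bis(benzyloxy)phenyl]-2-Fv-prop-2-en-1-yl]oxy}-2-ethenylbenzene (metathesis precursor) | CC(C)(C)[Si](C)(C)O[C@@H]1C[C@H](c2ccc(OCc3ccccc3)cc2)Oc2c(C(=C)[C@@H](Oc3cc(OCc4ccccc4)cc(OCc4ccccc4)c3C=C)c3ccc(OCc4ccccc4)c(OCc4ccccc4)c3)c(OCc3ccccc3)cc(OCc3ccccc3)c21 | intermediate
23 | (2S)-5,7-bis(benzyloxy)-2-[3,4-bis(benzyloxy)phenyl]-3-Fv-2H-chromene (flav-3-ene) | CC(C)(C)[Si](C)(C)O[C@@H]1C[C@H](c2ccc(OCc3ccccc3)cc2)Oc2c(C3=Cc4c(OCc5ccccc5)cc(OCc5ccccc5)cc4O[C@H]3c3ccc(OCc4ccccc4)c(OCc4ccccc4)c3)c(OCc3ccccc3)cc(OCc3ccccc3)c21 | intermediate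
24 | (2R,3R,4S)-4-boranyl-5,7-bis(benzyloxy)-2-[3,4-bis(benzyloxy)phenyl]-3-Fv-chromane (alkylborane; 2,3-cis and 3,4-trans) | CC(C)(C)[Si](C)(C)O[C@@H]1C[C@H](c2ccc(OCc3ccccc3)cc2)Oc2c([C@H]3[C@H](B)c4c(OCc5ccccc5)cc(OCc5ccccc5)cc4O[C@H]3c3ccc(OCc4ccccc4)c(OCc4ccccc4)c3)c(OCc3ccccc3)cc(OCc3ccccc3)c21 | intermediate (not isolated)
25 | (2R,3S,4S)-5,7-bis(benzyloxy)-2-[3,4-bis(benzyloxy)phenyl]-3-Fv-chroman-4-ol | CC(C)(C)[Si](C)(C)O[C@@H]1C[C@H](c2ccc(OCc3ccccc3)cc2)Oc2c([C@H]3[C@H](O)c4c(OCc5ccccc5)cc(OCc5ccccc5)cc4O[C@H]3c3ccc(OCc4ccccc4)c(OCc4ccccc4)c3)c(OCc3ccccc3)cc(OCc3ccccc3)c21 | intermediate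
26 | (2R,3S,4S)-5,7-bis(benzyloxy)-2-[3,4-bis(benzyloxy)phenyl]-3-[(2R,4R)-5,7-bis(benzyloxy)-2-[4-(benzyloxy)phenyl]-4-hydroxychroman-8-yl]chroman-4-ol | O[C@@H]1C[C@H](c2ccc(OCc3ccccc3)cc2)Oc2c([C@H]3[C@H](O)c4c(OCc5ccccc5)cc(OCc5ccccc5)cc4O[C@H]3c3ccc(OCc4ccccc4)c(OCc4ccccc4)c3)c(OCc3ccccc3)cc(OCc3ccccc3)c21 | intermediate
27 | (2R,3R)-5,7-bis(benzyloxy)-2-[3,4-bis(benzyloxy)phenyl]-3-[(2R)-5,7-bis(benzyloxy)-2-[4-(benzyloxy)phenyl]-4-oxochroman-8-yl]chroman-4-one | O=C1C[C@H](c2ccc(OCc3ccccc3)cc2)Oc2c([C@H]3C(=O)c4c(OCc5ccccc5)cc(OCc5ccccc5)cc4O[C@H]3c3ccc(OCc4ccccc4)c(OCc4ccccc4)c3)c(OCc3ccccc3)cc(OCc3ccccc3)c21 | intermediate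
28 | (2R,3R)-2-(3,4-dihydroxyphenyl)-5,7-dihydroxy-3-[(2R)-5,7-dihydroxy-2-(4-hydroxyphenyl)-4-oxochroman-8-yl]chroman-4-one | O=C1C[C@H](c2ccc(O)cc2)Oc2c1c(O)cc(O)c2[C@H]1C(=O)c2c(O)cc(O)cc2O[C@H]1c1ccc(O)c(O)c1 | target

**Step count**
- Total: 20 steps.
- Longest linear sequence: 18 steps (1–6, 8–10, 12–20).

**Steps most likely to fail**

Step 10. Both carbonyl substituents are sp2 groups, so the oxazaborolidine may discriminate them poorly or in the opposite sense, giving low facial selectivity. The fallback sets out from enone 14. Luche reduction (NaBH4, CeCl3·7H2O, MeOH/THF, −40 °C) gives the carbinol as its two C1 epimers, mixture F1. Because fragment 2 is already enantiopure, these are diastereomers; they are separated by preparative HPLC and assigned by Mosher ester analysis. The (1R)-epimer is re-oxidised to 14 with MnO2 and recycled; the (1S)-epimer is 15, where the route is rejoined.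

Step 16. The carbene may rest as an ortho-alkoxy-chelated benzylidene on the doubly ortho-oxygenated ring A styrene and fail to reach the crowded 1,1-disubstituted alkene, so that the diene is recovered or isomerised. The fallback is a relay metathesis that sets out from aldehyde 21. Wittig reaction with the ylide of (hex-5-en-1-yl)triphenylphosphonium bromide (KOt-Bu, THF) gives 1,5-bis(benzyloxy)-3-{[(1S)-1-[3,4-bis(benzyloxy)phenyl]-2-Fv-prop-2-en-1-yl]oxy}-2-[(1Z)-hepta-1,6-dien-1-yl]benzene F2. With the same ruthenium catalyst, loading now occurs on the unhindered terminal alkene; loss of cyclopentene delivers the C4 alkylidene directly beside C3, and closure gives 23, where the route is rejoined.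

Step 17. Boron may add at C3 (the electron-rich ring A and the allylic oxygen favour this electronically), or addition may be slow or occur on the wrong face at the crowded trisubstituted alkene. The fallback sets out from 23. Homogeneous hydrogenation with the Crabtree catalyst [Ir(cod)(PCy3)(py)]PF6 (H2, CH2Cl2) spares the benzyl ethers and should add hydrogen anti to ring B, giving (2R,3R)-5,7-bis(benzyloxy)-2-[3,4-bis(benzyloxy)phenyl]-3-Fv-chromane F3, the 2,3-cis flavan. Benzylic hydroxylation at C4 with DDQ and water in CH2Cl2, as practised on benzylated flavans, should bring the hydroxyl in trans to the C3 aryl group and give 25, where the route is rejoined. If C4'' were oxidised as well, it would only reach the ketone level that step 19 requires.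

**Further compounds**
F1 | step 10 | 1-[3,4-bis(benzyloxy)phenyl]-2-Fv-prop-2-en-1-ol, mixture of (1S)- and (1R)-epimers | CC(C)(C)[Si](C)(C)O[C@@H]1C[C@H](c2ccc(OCc3ccccc3)cc2)Oc2c(C(=C)C(O)c3ccc(OCc4ccccc4)c(OCc4ccccc4)c3)c(OCc3ccccc3)cc(OCc3ccccc3)c21
F2 | step 16 | 1,5-bis(benzyloxy)-3-{[(1S)-1-[3,4-bis(benzyloxy)phenyl]-2-Fv-prop-2-en-1-yl]oxy}-2-[(1Z)-hepta-1,6-dien-1-yl]benzene | CC(C)(C)[Si](C)(C)O[C@@H]1C[C@H](c2ccc(OCc3ccccc3)cc2)Oc2c(C(=C)[C@@H](Oc3cc(OCc4ccccc4)cc(OCc4ccccc4)c3/C=C\CCCC=C)c3ccc(OCc4ccccc4)c(OCc4ccccc4)c3)c(OCc3ccccc3)cc(OCc3ccccc3)c21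
F3 | step 17 | (2R,3R)-5,7-bis(benzyloxy)-2-[3,4-bis(benzyloxy)phenyl]-3-Fv-chromane (2,3-cis) | CC(C)(C)[Si](C)(C)O[C@@H]1C[C@H](c2ccc(OCc3ccccc3)cc2)Oc2c([C@H]3Cc4c(OCc5ccccc5)cc(OCc5ccccc5)cc4O[C@H]3c3ccc(OCc4ccccc4)c(OCc4ccccc4)c3)c(OCc3ccccc3)cc(OCc3ccccc3)c21
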